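The route rests on cutting ring A (C1–C5, C10) across C10–C1 and C5–C4. The spiro carbon C10, which ring A shares with the δ-lactone, and its neighbour C5 with the C6 oxymethyl branch are read as an exocyclic enal (C10=C5–C6HO) on the finished lactone–bicyclo[3.2.1]octanone. C1–C4 with the C4 methyl and C19 oxymethyl are a silylated (E)-2-methylpenta-2,4-dienol. One Lewis-acid-promoted Diels–Alder reaction closes ring A, forms both bonds and sets the quaternary centres C10 and C4. The tricyclic enal comes from an Achmatowicz pyranone by a first Diels–Alder reaction and a rhodium hydroacylation.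

Key step: step 15

Remarks
* Atom labels follow the ent-kaurane numbering of the target: ring A = C1–C5 and C10; lactone ring = C7, C8, C9, C10, C20 and O; ring C = C8, C9, C11–C14; ring D = C8, C13–C16; C17 is the exocyclic methylene, C18 the methyl and C19 the hydroxymethyl on C4, C6 the acetoxymethyl on C5.
* Assumption: 2-(trimethylsilylmethyl)buta-1,3-diene (12) is taken as a purchasable reagent (otherwise one step from isoprene by metalation and silylation).
* Compounds 9 and 10 are racemic; 15 is a mixture of C10 epimers that converges in step 11.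

Step 1
Reactants: 1 acrolein; 2 ethyl 2-(triphenyl-λ5-phosphanylidene)propanoate
Product: 3 ethyl (2E)-2-methylpenta-2,4-dienoate
Conditions: CH2Cl2, 0 °C to rt
Reagents that add atoms: none
Why: Wittig olefination with a stabilised ylide should give the (E)-trisubstituted alkene, the ester ending trans to the vinyl group.

Step 2
Reactants: 3 ethyl (2E)-2-methylpenta-2,4-dienoate
Product: 4 (2E)-2-methylpenta-2,4-dien-1-ol
Conditions: i-Bu2AlH, CH2Cl2, −78 °C
Reagents that add atoms: none
Why: 1,2-Reduction of the conjugated ester by the aluminium hydride gives the dienol without touching the diene.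

Step 3
Reactants: 4 (2E)-2-methylpenta-2,4-dien-1-ol
Product: 5 tert-butyl(dimethyl){[(2E)-2-methylpenta-2,4-dien-1-yl]oxy}silane
Conditions: TBSCl, imidazole, DMF, rt
Reagents that add atoms: tert-butyldimethylsilyl chloride (CC(C)(C)[Si](C)(C)Cl)
Why: Silyl ether formation masks the future C19 hydroxyl so that it stays free of acetate at the end.

Step 4
Reactants: 6 4-bromofuran-2-carbaldehyde
Product: 7 (4-bromofuran-2-yl)methanol
Conditions: NaBH4, MeOH, 0 °C
Reagents that add atoms: none
Why: Borohydride reduction of the aldehyde gives the furfuryl alcohol required for the Achmatowicz step.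

Step 5
Reactants: 7 (4-bromofuran-2-yl)methanol
Product: 8 methyl 5-(hydroxymethyl)furan-3-carboxylate
Conditions: Pd(OAc)2 (5 mol %), Xantphos, CO (1 atm), Et3N, MeOH/DMF, 70 °C
Reagents that add atoms: carbon monoxide ([C-]#[O+]); methanol (CO)
Why: Palladium-catalysed alkoxycarbonylation of the heteroaryl bromide installs the ester carbon that becomes C15.

Step 6
Reactants: 8 methyl 5-(hydroxymethyl)furan-3-carboxylate
Product: 9 methyl 2-hydroxy-5-oxo-5,6-dihydro-2H-pyran-3-carboxylate (racemic lactol)
Conditions: NBS, NaHCO3, THF/H2O (4:1), 0 °C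
Reagents that add atoms: water (O)
Why: Achmatowicz oxidative ring expansion of the furfuryl alcohol gives the pyranone that already holds C7, C8, C9, C10, C20 and the ring oxygen of the later lactone.

Step 7
Reactants: 9 methyl 2-hydroxy-5-oxo-5,6-dihydro-2H-pyran-3-carboxylate
Product: 10 methyl 2-[(tert-butoxycarbonyl)oxy]-5-oxo-5,6-dihydro-2H-pyran-3-carboxylate (racemic)
Conditions: Boc2O, DMAP (cat.), CH2Cl2, −78 to −30 °C
Reagents that add atoms: di-tert-butyl dicarbonate (CC(C)(C)OC(=O)OC(=O)OC(C)(C)C)
Why: O-Acylation of the lactol gives the allylic carbonate needed for palladium π-allyl chemistry.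

Step 8
Reactants: 10 methyl 2-[(tert-butoxycarbonyl)oxy]-5-oxo-5,6-dihydro-2H-pyran-3-carboxylate
Product: 11 methyl (2S)-2-methoxy-5-oxo-5,6-dihydro-2H-pyran-3-carboxylate
Conditions: tris(dibenzylideneacetone)dipalladium–chloroform (2.5 mol %, zerovalent palladium), (S,S)-N,N′-(cyclohexane-1,2-diyl)bis[2-(diphenylphosphino)benzamide] (7.5 mol %), MeOH, CH2Cl2, 0 °C
Reagents that add atoms: methanol (CO)
Why: Palladium-catalysed asymmetric allylic etherification (dynamic kinetic asymmetric transformation through the π-allyl complex) should put methoxide on one face of C7, the ligand antipode being the one that gives the (2S) acetal.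

Step 9
Reactants: 11 methyl (2S)-2-methoxy-5-oxo-5,6-dihydro-2H-pyran-3-carboxylate; 12 trimethyl(2-methylidenebut-3-en-1-yl)silane
Product: 14 methyl (1S)-1-methoxy-7-methylidene-4-oxoperhydroisochromene-8a-carboxylate (cis-fused), via allylsilane cycloadduct 13 (not isolated)
Conditions: PhMe, 80 °C; then CF3CO2H, CH2Cl2, 0 °C
Reagents that add atoms: none
Why: In the Diels–Alder reaction the nucleophilic diene terminus should bond to C8 (β to the ketone, para orientation) on the face anti to the C7 methoxy group, which sets C8 and C9 with a cis ring fusion, and protodesilylation of the allylsilane then shifts the alkene to the exocyclic C13=C16 position.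

Step 10
Reactants: 14 methyl (1S)-1-methoxy-7-methylidene-4-oxoperhydroisochromene-8a-carboxylate
Product: 15 [(1S)-4-hydroxy-1-methoxy-7-methylideneperhydroisochromen-8a-yl]methanol (C10 epimers)
Conditions: LiAlH4, THF, 0 °C
Reagents that add atoms: none
Why: Hydride reduction takes the ester to the primary alcohol and unavoidably the C10 ketone to the alcohol, both being reoxidised in step 11.

Step 11
Reactants: 15 [(1S)-4-hydroxy-1-methoxy-7-methylideneperhydroisochromen-8a-yl]methanol
Product: 16 (1S)-1-methoxy-7-methylidene-4-oxoperhydroisochromene-8a-carbaldehyde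
Conditions: Dess–Martin periodinane, NaHCO3, CH2Cl2, rt
Reagents that add atoms: none
Why: Dess–Martin oxidation of both alcohols returns the C10 ketone and gives the non-enolisable C15 aldehyde.

Step 12
Reactants: 16 (1S)-1-methoxy-7-methylidene-4-oxoperhydroisochromene-8a-carbaldehyde
Product: 17 tricyclic methyl acetal (bicyclo[3.2.1]octan-6-one fused to the C7-methoxy tetrahydropyran-4-one)
Conditions: [Rh(C7H8)(Ph2PCH2CH2PPh2)]BF4 (5 mol %, monovalent rhodium, C7H8 = norbornadiene, pre-hydrogenated), CH2Cl2, rt
Reagents that add atoms: none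
Why: Intramolecular rhodium-catalysed hydroacylation of the pent-4-enal unit C15–C8–C14–C13=C16 closes ring D as the cyclopentanone, and the bridge can only form on the face of ring C that carries the formyl group, which fixes C13.

Step 13
Reactants: 17 tricyclic methyl acetal
Product: 18 tricyclic diketo lactone (C7 lactone, C10 and C15 ketones)
Conditions: CrO3, H2SO4, acetone/H2O, 0 °C to rt
Reagents that add atoms: water (O)
Why: Jones oxidation hydrolyses the methyl acetal and oxidises the lactol to the δ-lactone, which erases the auxiliary C7 stereocentre.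

Step 14
Reactants: 18 tricyclic diketo lactone
Product: 20 (2Z)-configured exocyclic enal C10=C5H–C6HO on the lactone, via unsaturated N-cyclohexyl imine 19 (not isolated)
Conditions: (EtO)2P(O)CH2CH=NC6H11, NaH, THF, 0 °C; then aq. (CO2H)2, rt
Reagents that add atoms: diethyl [2-(cyclohexylimino)ethyl]phosphonate (CCOP(=O)(CC=NC1CCCCC1)OCC); water (O)
Why: Horner–Wadsworth–Emmons formyl-olefination should take place at the more electrophilic α-acyloxy ketone C10 and not at the neopentyl bridged ketone C15, and hydrolysis of the azadiene gives the enal with the formyl group on the less encumbered C20 side.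

Step 15
Reactants: 20 exocyclic enal; 5 tert-butyl(dimethyl){[(2E)-2-methylpenta-2,4-dien-1-yl]oxy}silane
Product: 21 spiro cycloadduct (ring A cyclohexene with C2=C3; C6 formyl, C19 silyloxymethyl and C20 on one face)
Conditions: Me2AlCl (2.5 equiv), CH2Cl2, −78 to −20 °C
Reagents that add atoms: none
Why: Me2AlCl activates the enal and the diene adds in a strongly asynchronous [4+2] cycloaddition in which the unsubstituted terminus C1 bonds first to the β-carbon C10, the developing positive charge being held by the doubly substituted C4, before the aluminium enolate carbon C5 closes onto C4. The closest known reaction type is the Lewis-acid-promoted Diels–Alder reaction of β,β-disubstituted enals and enones with 1,3-dienes used for spiroannulation. Ring A is closed by this intermolecular cycloaddition alone, through a six-membered transition state in which both new σ-bonds (C10–C1 and C5–C4) form on one face of the alkene. C10 is controlled by the cis-fused lactone–bicyclooctane, whose C11 and C14 cover one face of the exocyclic alkene so that the diene should add on the face of H9 and place C1 syn to H9; C4 is controlled by the endo orientation (diene over the formyl group and C20, away from C9) together with the E geometry of 5, which puts the silyloxymethyl group cis to C20; C5 follows from suprafacial addition to the (Z)-enal (formyl cis to C20) and is corrected in step 16. The step needs regioselectivity (C1 and not C4 bonding to C10), secured by the two donor substituents on C4 and the β-electrophilicity of the enal, and chemoselectivity for the enal over the C15 ketone and the lactone, secured by the higher Lewis basicity and the conjugation of the aldehyde.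

Step 16
Reactants: 21 spiro cycloadduct
Product: 22 C5 epimer of 21 (formyl group cis to C9 and to the C4 methyl group)
Conditions: DBU (0.3 equiv), PhMe, 40 °C
Reagents that add atoms: none
Why: Base-mediated epimerisation α to the aldehyde should favour the epimer with the formyl group axial and anti to C20 and to the C4 silyloxymethyl group, where it keeps two instead of four gauche contacts with the flanking quaternary centres.

Step 17
Reactants: 22 C5-epimerised aldehyde
Product: 23 C6 primary alcohol
Conditions: NaBH(OAc)3, PhH, 60 °C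
Reagents that add atoms: none
Why: Triacetoxyborohydride reduces the aldehyde but not the C15 ketone or the lactone.

Step 18
Reactants: 23 C6 primary alcohol
Product: 24 allylic diol (C1 hydroxyl cis to C6 and C9)
Conditions: SeO2 (0.5 equiv), t-BuOOH, CH2Cl2, rt
Reagents that add atoms: selenium dioxide (O=[Se]=O); tert-butyl hydroperoxide (CC(C)(C)OO)
Why: Selenium dioxide allylic hydroxylation (ene reaction then [2,3]-sigmatropic shift) can only occur at C1, the single allylic CH2 of the C2=C3 alkene, and should deliver oxygen suprafacially on the face anti to the axial C20, cis to C6.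

Step 19
Reactants: 24 allylic diol
Product: 25 saturated ring A diol
Conditions: H2 (1 atm), [Ir(C8H12)(P(C6H11)3)(C5H5N)]PF6 (5 mol %, monovalent iridium), CH2Cl2, rt
Reagents that add atoms: none
Why: Hydroxyl-directed homogeneous hydrogenation saturates C2=C3 without hydrogenolysis of the allylic C–O bond or reduction of the ketone.

Step 20
Reactants: 25 saturated ring A diol
Product: 26 C1 and C6 diacetate (C19 silyl ether)
Conditions: Ac2O, DMAP, pyridine, CH2Cl2, rt
Reagents that add atoms: acetic anhydride (CC(=O)OC(C)=O)
Why: DMAP-catalysed acetylation esterifies the C1 and C6 hydroxyls while C19 stays silylated.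

Step 21
Reactants: 26 diacetate
Product: 27 15-oxo-16(17)-ene diacetate (C19 silyl ether)
Conditions: (CH2O)n, N-methylanilinium trifluoroacetate, THF, 65 °C
Reagents that add atoms: formaldehyde, used as paraformaldehyde (C=O)
Why: Mannich-type α-methylenation at C16, the only enolisable position of the C15 ketone, installs the exocyclic enone without strong base.

Step 22
Reactants: 27 silyl-protected enone
Product: 28 CNP0370815.4 (target)
Conditions: HF·pyridine, THF, 0 °C to rt
Reagents that add atoms: none
Why: Fluoride-mediated desilylation frees the C19 hydroxyl without touching the acetates, the lactone or the enone.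

Compound list
1 | prop-2-enal (acrolein) | C=CC=O | starting material
2 | ethyl 2-(triphenyl-λ5-phosphanylidene)propanoate | CCOC(=O)C(C)=P(c1ccccc1)(c1ccccc1)c1ccccc1 | starting material
3 | ethyl (2E)-2-methylpenta-2,4-dienoate | C=C/C=C(\C)C(=O)OCC | intermediate
4 | (2E)-2-methylpenta-2,4-dien-1-ol | C=C/C=C(\C)CO | intermediate
5 | tert-butyl(dimethyl){[(2E)-2-methylpenta-2,4-dien-1-yl]oxy}silane | C=C/C=C(\C)CO[Si](C)(C)C(C)(C)C | intermediate
6 | 4-bromofuran-2-carbaldehyde | O=Cc1cc(Br)co1 | starting material
7 | (4-bromofuran-2-yl)methanol | OCc1cc(Br)co1 | intermediate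
8 | methyl 5-(hydroxymethyl)furan-3-carboxylate | COC(=O)c1coc(CO)c1 | intermediate
9 | methyl 2-hydroxy-5-oxo-5,6-dihydro-2H-pyran-3-carboxylate, racemic | COC(=O)C1=CC(=O)COC1O | intermediate
10 | methyl 2-[(tert-butoxycarbonyl)oxy]-5-oxo-5,6-dihydro-2H-pyran-3-carboxylate, racemic | COC(=O)C1=CC(=O)COC1OC(=O)OC(C)(C)C | intermediate
11 | methyl (2S)-2-methoxy-5-oxo-5,6-dihydro-2H-pyran-3-carboxylate | COC(=O)C1=CC(=O)CO[C@@H]1OC | intermediate
12 | trimethyl(2-methylidenebut-3-en-1-yl)silane | C=CC(=C)C[Si](C)(C)C | starting material
13 | methyl (1S)-1-methoxy-4-oxo-7-[(trimethylsilyl)methyl]-3,4,4a,5-tetrahydro-1H-isochromene-8a(8H)-carboxylate, cis-fused, OMe cis to CO2Me, formed in situ | COC(=O)[C@]23CC(C[Si](C)(C)C)=CC[C@H]2C(=O)CO[C@@H]3OC | intermediate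
14 | methyl (1S)-1-methoxy-7-methylidene-4-oxoperhydroisochromene-8a-carboxylate, cis-fused, H-4a (H9) and OMe cis to CO2Me | COC(=O)[C@]23CC(=C)CC[C@H]2C(=O)CO[C@@H]3OC | intermediate
15 | [(1S)-4-hydroxy-1-methoxy-7-methylideneperhydroisochromen-8a-yl]methanol, cis-fused, both C10 epimers | OC[C@]23CC(=C)CC[C@H]2C(O)CO[C@@H]3OC | intermediate
16 | (1S)-1-methoxy-7-methylidene-4-oxoperhydroisochromene-8a-carbaldehyde, cis-fused | O=C[C@]23CC(=C)CC[C@H]2C(=O)CO[C@@H]3OC | intermediate
17 | tricyclic methyl acetal: bicyclo[3.2.1]octan-6-one (C15 ketone) fused at C8–C9 to the tetrahydropyran-4-one (C7 (S)-methyl acetal, C10 ketone), H9 cis to C15 | C1C(=O)[C@]23C[C@H]1CC[C@H]2C(=O)CO[C@@H]3OC | intermediate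
18 | tricyclic diketo lactone: as 17 but C7 is the δ-lactone carbonyl | C1C(=O)[C@]23C[C@H]1CC[C@H]2C(=O)COC3=O | intermediate
19 | N-cyclohexyl imine of enal 20, formed in situ | C1C(=O)[C@]23C[C@H]1CC[C@H]2/C(=C/C=N/C1CCCCC1)COC3=O | intermediate
20 | (2Z)-2-(lactone-C10-ylidene)acetaldehyde: exocyclic enal C10=C5H–C6HO on 18, formyl group on the C20 side | C1C(=O)[C@]23C[C@H]1CC[C@H]2/C(=C/C=O)COC3=O | intermediate
21 | spiro cycloadduct: ring A cyclohexene (C2=C3), C4 with CH3 and CH2OTBS, C5 with CHO; CHO, CH2OTBS and C20 on one face, C1 syn to H9 | C1C(=O)[C@]23C[C@H]1CC[C@H]2[C@@]1(COC3=O)CC=C[C@](C)(CO[Si](C)(C)C(C)(C)C)[C@@H]1C=O | intermediate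
22 | C5 epimer of 21: CHO cis to C9 and to the C4 methyl group | C1C(=O)[C@]23C[C@H]1CC[C@H]2[C@@]1(COC3=O)CC=C[C@](C)(CO[Si](C)(C)C(C)(C)C)[C@H]1C=O | intermediate
23 | C6 primary alcohol from 22 | C1C(=O)[C@]23C[C@H]1CC[C@H]2[C@@]1(COC3=O)CC=C[C@](C)(CO[Si](C)(C)C(C)(C)C)[C@H]1CO | intermediate
24 | C1 allylic alcohol of 23, 1-OH cis to C6 and C9 | C1C(=O)[C@]23C[C@H]1CC[C@H]2[C@@]1(COC3=O)[C@@H](O)C=C[C@](C)(CO[Si](C)(C)C(C)(C)C)[C@H]1CO | intermediate
25 | saturated ring A 1,6-diol, C19 silyl ether | C1C(=O)[C@]23C[C@H]1CC[C@H]2[C@@]1(COC3=O)[C@@H](O)CC[C@](C)(CO[Si](C)(C)C(C)(C)C)[C@H]1CO | intermediate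
26 | 1,6-diacetate, C19 silyl ether, C15 ketone | C1C(=O)[C@]23C[C@H]1CC[C@H]2[C@@]1(COC3=O)[C@@H](OC(C)=O)CC[C@](C)(CO[Si](C)(C)C(C)(C)C)[C@H]1COC(C)=O | intermediate
27 | 1,6-diacetate, C19 silyl ether, 15-oxo-16(17)-ene | C=C1C(=O)[C@]23C[C@H]1CC[C@H]2[C@@]1(COC3=O)[C@@H](OC(C)=O)CC[C@](C)(CO[Si](C)(C)C(C)(C)C)[C@H]1COC(C)=O | intermediate
28 | CNP0370815.4 | C=C1C(=O)[C@]23C[C@H]1CC[C@H]2[C@@]1(COC3=O)[C@@H](OC(C)=O)CC[C@](C)(CO)[C@H]1COC(C)=O | target

Total step count: 22. Longest linear sequence: 19 steps (steps 4 to 22, from 6).

Steps most likely to fail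

Step 15. The hindered alkene may not be attacked before the diene is consumed by Lewis-acid-induced oligomerisation, or the allyl cation may lose a proton instead of closing onto C5. The fallback sets out from 20 and comes back at 21, using a more nucleophilic 2-silyloxy diene and removing its oxygen afterwards. Wittig reaction of 1-[(tert-butyldimethylsilyl)oxy]propan-2-one with 1-(triphenyl-λ5-phosphanylidene)propan-2-one should give (3E)-5-[(tert-butyldimethylsilyl)oxy]-4-methylpent-3-en-2-one F1. Soft enolisation (Me3SiOTf, Et3N) converts it into tert-butyl(dimethyl){[(2E)-2-methyl-4-[(trimethylsilyl)oxy]penta-2,4-dien-1-yl]oxy}silane F2. Its cycloaddition to 20 under mixed AlBr3/AlMe3 activation, a known way to join hindered silyloxy dienes and β,β-disubstituted acceptors, should give the cycloadduct trimethylsilyl enol ether F3 with the same regio- and facial preferences. CsF and PhNTf2 turn this into the C2 enol triflate F4, and Pd(OAc)2/PPh3 with Bu3N and HCO2H reduces the triflate to the C2=C3 alkene 21.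

Step 16. The equilibration may stall at a mixture or leave the kinetic configuration in place if the two epimers differ too little in energy. The fallback sets out from 21 and comes back at 22 under kinetic instead of thermodynamic control. Deprotonation with KN(SiMe3)2 (2.2 equiv, THF, −78 °C; the C15 ketone is enolised as well) is followed by a quench with 2,6-di-tert-butylphenol, so that the proton should enter C5 on the face away from C9. No new compound is formed on this path (F0).

Step 18. Oxygen delivery may show poor facial selectivity, or the allylic alcohol may be over-oxidised to the enone. The fallback sets out from 23 and comes back at 24 by oxidation and reduction instead of direct hydroxylation. The crude hydroxylation mixture is taken on purpose to the C1 enone F5 with MnO2, which leaves the saturated C6 alcohol alone. Luche reduction (NaBH4, CeCl3·7H2O, MeOH, −78 °C) of the conjugated ketone, expected to be faster than that of the bridged C15 ketone, should then deliver hydride anti to the axial C6 hydroxymethyl group and give 24.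

Further compounds
F1 | step 15 | (3E)-5-[(tert-butyldimethylsilyl)oxy]-4-methylpent-3-en-2-one | CC(=O)/C=C(\C)CO[Si](C)(C)C(C)(C)C
F2 | step 15 | tert-butyl(dimethyl){[(2E)-2-methyl-4-[(trimethylsilyl)oxy]penta-2,4-dien-1-yl]oxy}silane | C=C(O[Si](C)(C)C)/C=C(\C)CO[Si](C)(C)C(C)(C)C
F3 | step 15 | cycloadduct trimethylsilyl enol ether (as 21 but C2 bears OSiMe3) | C1C(=O)[C@]23C[C@H]1CC[C@H]2[C@@]1(COC3=O)CC(O[Si](C)(C)C)=C[C@](C)(CO[Si](C)(C)C(C)(C)C)[C@@H]1C=O
F4 | step 15 | C2 enol triflate (as 21 but C2 bears OSO2CF3) | C1C(=O)[C@]23C[C@H]1CC[C@H]2[C@@]1(COC3=O)CC(OS(=O)(=O)C(F)(F)F)=C[C@](C)(CO[Si](C)(C)C(C)(C)C)[C@@H]1C=O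
F0 | step 16 | none | none
F5 | step 18 | C1 enone (as 24 but C1 is a ketone conjugated to C2=C3) | C1C(=O)[C@]23C[C@H]1CC[C@H]2[C@@]1(COC3=O)C(=O)C=C[C@](C)(CO[Si](C)(C)C(C)(C)C)[C@H]1CO
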